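**Plan**

1. Numbering: C1 is the ring carbonyl carbon, C2=C3 the enone alkene, C4 and C5 the secondary carbinols, and C6 the tertiary carbinol that carries the (Z)-henicos-12-enyl chain.
2. Retrosynthesis: after removal of two 2-naphthylmethyl ethers, the ring is cut at C5–C6 and at C2=C3, a [3+3] disconnection. It is possible because the C1 ketone is flanked by two donor carbons (C6 and C2) and C4 lies between two carbons that can both be carbonyl carbons (C5 and C3). The pieces are enol silane 7 (C6–C1–C2 with the chain) and aldehyde acetal 13 (C5–C4–C3).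
3. Forward: 7 comes from erucyl alcohol (its C1 becomes C6) and ethyl vinyl ether (C1 and C2), so the chain is present from the start. 13 comes from (R)-glyceraldehyde acetonide. The six-membered ring, the only ring, arises in one flask in step 9 (C5–C6 first, then C2=C3), and oxidative deprotection ends the route.
4. Stereochemistry: C4 is bought with (R)-glyceraldehyde acetonide. C5 follows from chelation control and C6 from simple diastereoselection in the same event. The Z-alkene is bought with erucyl alcohol.

Key step: step 9

**Route**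

Step 1
Reactants: 1 (Z)-docos-13-en-1-ol (erucyl alcohol)
Product: 2 (Z)-docos-13-enal
Conditions: 2,2,6,6-tetramethylpiperidin-1-oxyl (TEMPO, 10 mol %), PhI(OAc)2, CH2Cl2, rt
Reagents that add atoms: none
Why: The oxoammonium-mediated alcohol oxidation should stop at the aldehyde and leave the isolated Z-alkene untouched; no stereocenter is formed.

Step 2
Reactants: 2 (Z)-docos-13-enal; 3 ethyl vinyl ether
Product: 6 (15Z)-3-(naphthalen-2-ylmethoxy)tetracos-15-en-2-one (racemic), via alkoxide adduct 4 (not isolated), via enol ether 5 (not isolated)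
Conditions: 3, t-BuLi, THF, –78 → 0 °C; 2, –78 °C; then 2-(bromomethyl)naphthalene, Bu4NI (cat.), N,N′-dimethylpropyleneurea, –78 °C → rt; then 1 M HCl, THF, rt
Reagents that add atoms: 2-(bromomethyl)naphthalene, BrCc1ccc2ccccc2c1; water, O
Why: 1-Ethoxyvinyllithium acts as an acetyl anion equivalent in a 1,2-addition, the lithium alkoxide is etherified in the same flask (Williamson ether synthesis) and mild acid hydrolyses the enol ether to the methyl ketone; the carbinol center is left racemic on purpose because it becomes trigonal in step 3.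

Step 3
Reactants: 6 (15Z)-3-(naphthalen-2-ylmethoxy)tetracos-15-en-2-one
Product: 7 trimethyl{[(15Z)-3-(naphthalen-2-ylmethoxy)tetracosa-2,15-dien-2-yl]oxy}silane (mixture of C2=C3 isomers)
Conditions: Me3SiCl, NaI, Et3N, MeCN–CH2Cl2, rt; pentane extraction, used crude
Reagents that add atoms: chlorotrimethylsilane, C[Si](C)(C)Cl
Why: Silylation under equilibrating conditions (thermodynamic enol silane formation with Me3SiI made in the flask) should favour the more substituted, oxygen-bearing enol silane toward the carbon that becomes C6 over the terminal one; the double-bond geometry need not be controlled.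

Step 4
Reactants: 8 (R)-2,2-dimethyl-1,3-dioxolane-4-carbaldehyde ((R)-glyceraldehyde acetonide)
Product: 9 (R)-3,3-dimethoxypropane-1,2-diol
Conditions: MeOH, p-toluenesulfonic acid monohydrate (cat.), rt → 40 °C; then Et3N (quench)
Reagents that add atoms: methanol, CO
Why: Acid-catalysed transacetalisation in methanol should turn the aldehyde into its dimethyl acetal and release the diol in one operation, the water from the first change being consumed in the second; the stereocenter takes no part.

Step 5
Reactants: 9 (R)-3,3-dimethoxypropane-1,2-diol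
Product: 10 (R)-3-[(tert-butyldiphenylsilyl)oxy]-1,1-dimethoxypropan-2-ol
Conditions: t-BuPh2SiCl, imidazole, CH2Cl2, 0 °C
Reagents that add atoms: tert-butyl(chloro)diphenylsilane, CC(C)(C)[Si](Cl)(c1ccccc1)c1ccccc1
Why: The bulky silyl chloride should silylate the primary hydroxyl of the 1,2-diol selectively (steric differentiation).

Step 6
Reactants: 10 (R)-3-[(tert-butyldiphenylsilyl)oxy]-1,1-dimethoxypropan-2-ol
Product: 11 tert-butyl{[(R)-3,3-dimethoxy-2-(naphthalen-2-ylmethoxy)propyl]oxy}diphenylsilane
Conditions: NaH, 2-(bromomethyl)naphthalene, Bu4NI (cat.), THF–DMF, 0 °C → rt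
Reagents that add atoms: 2-(bromomethyl)naphthalene, BrCc1ccc2ccccc2c1
Why: Williamson ether synthesis on the secondary alkoxide installs a chelating, Lewis-acid-tolerant and oxidatively removable arylmethyl ether; the bulky silyl group on the primary oxygen is not expected to migrate at this temperature.

Step 7
Reactants: 11 tert-butyl{[(R)-3,3-dimethoxy-2-(naphthalen-2-ylmethoxy)propyl]oxy}diphenylsilane
Product: 12 (R)-3,3-dimethoxy-2-(naphthalen-2-ylmethoxy)propan-1-ol
Conditions: Bu4NF, THF, 0 °C → rt
Reagents that add atoms: none
Why: Fluoride-induced desilylation cleaves only the Si–O bond; the ether and the acetal are inert.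

Step 8
Reactants: 12 (R)-3,3-dimethoxy-2-(naphthalen-2-ylmethoxy)propan-1-ol
Product: 13 (R)-3,3-dimethoxy-2-(naphthalen-2-ylmethoxy)propanal
Conditions: 2,2,6,6-tetramethylpiperidin-1-oxyl (TEMPO, 10 mol %), PhI(OAc)2, CH2Cl2, rt; used at once
Reagents that add atoms: none
Why: The non-basic oxoammonium oxidation should give the configurationally labile α-alkoxy aldehyde without epimerisation.

Step 9
Reactants: 7 trimethyl{[(15Z)-3-(naphthalen-2-ylmethoxy)tetracosa-2,15-dien-2-yl]oxy}silane; 13 (R)-3,3-dimethoxy-2-(naphthalen-2-ylmethoxy)propanal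
Product: 16 (4S,5R,6R)-6-[(Z)-henicos-12-en-1-yl]-5-hydroxy-4,6-bis(naphthalen-2-ylmethoxy)cyclohex-2-en-1-one, via aldol adduct 14 (not isolated), via methoxy ketone 15 (not isolated)
Conditions: 13, TiCl4 (1.0 equiv), CH2Cl2, –78 °C; 7 (1.0 equiv), –78 °C; then TiCl4 (1.2 equiv), i-Pr2NEt (1.3 equiv), –78 → –20 °C; then DBU (1,8-diazabicyclo[5.4.0]undec-7-ene, 4 equiv), –20 → 0 °C; aqueous NaHCO3 work-up
Reagents that add atoms: none
Why: TiCl4 binds 13 as the five-membered chelate of the aldehyde oxygen and the C4 ether oxygen, enol silane 7 adds through C6 in an open transition state (Mukaiyama aldol addition, C5–C6) to give aldolate 14, the second equivalent of TiCl4 then ionises the dimethyl acetal to the C3 oxocarbenium ion while i-Pr2NEt turns the chelated α-alkoxy methyl ketone into its C2 titanium enolate, which closes the ring (C2–C3, 15), and DBU removes methanol by E1cB elimination to set the enone. The closest known reaction types are the chelation-controlled Mukaiyama aldol addition of enol silanes to α-alkoxy aldehydes and the addition of titanium enolates of α-benzyloxy methyl ketones to dimethyl acetals, run here one after the other in one flask. The six-membered carbocycle is closed in the 6-(enolendo)-exo-trig mode. C5 is controlled by the rigid chelate, in which the nucleophile should come in anti to the C3 substituent, placing O5 syn to O4 along the chain and therefore trans on the ring. C6 is controlled by simple diastereoselection in the open transition state, where the small ether oxygen of 7 should lie over the chelate and the long chain take the open quadrant, the sense known for α-alkyl enol silanes (alkyl syn to the new hydroxyl) and for O-arylmethyl glycolate enol silanes (ether oxygen anti), so that O6 should end cis to O5 on the ring whatever the geometry of 7. The step needs chemoselectivity for the aldehyde over the acetal, secured because the first equivalent of TiCl4 is tied up in the chelate and the electron-poor α-alkoxy acetal is ionised only when more Lewis acid is added, and it needs a single site of enolisation in the second stage, secured because C6 is then quaternary so that only the C2 methyl group can be deprotonated and only C2=C3 can form.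

Step 10
Reactants: 16 (4S,5R,6R)-6-[(Z)-henicos-12-en-1-yl]-5-hydroxy-4,6-bis(naphthalen-2-ylmethoxy)cyclohex-2-en-1-one
Product: 17 (4S,5R,6R)-6-[(Z)-henicos-12-en-1-yl]-4,5,6-trihydroxycyclohex-2-en-1-one (CNP0376716.1)
Conditions: DDQ (2,3-dichloro-5,6-dicyano-1,4-benzoquinone), CH2Cl2–pH 7 phosphate buffer (10:1), 0 °C → rt
Reagents that add atoms: none
Why: DDQ should oxidise both naphthylmethyl ethers by hydride abstraction to oxocarbenium ions that water hydrolyses (oxidative arylmethyl ether cleavage), under neutral conditions that should spare the enone, the tertiary α-ketol and the isolated Z-alkene; no stereocenter is touched.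

**Compound list**

1 | (Z)-docos-13-en-1-ol (erucyl alcohol) | CCCCCCCC/C=C\CCCCCCCCCCCCO | starting material
2 | (Z)-docos-13-enal | CCCCCCCC/C=C\CCCCCCCCCCCC=O | intermediate
3 | ethyl vinyl ether | C=COCC | starting material
4 | (15Z)-2-ethoxytetracosa-1,15-dien-3-ol (racemic, present as its lithium alkoxide) | CCCCCCCC/C=C\CCCCCCCCCCCC(O)C(=C)OCC | intermediate
5 | 2-({[(15Z)-2-ethoxytetracosa-1,15-dien-3-yl]oxy}methyl)naphthalene (racemic) | CCCCCCCC/C=C\CCCCCCCCCCCC(OCc1ccc2ccccc2c1)C(=C)OCC | intermediate
6 | (15Z)-3-(naphthalen-2-ylmethoxy)tetracos-15-en-2-one (racemic) | CCCCCCCC/C=C\CCCCCCCCCCCC(OCc1ccc2ccccc2c1)C(C)=O | intermediate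
7 | trimethyl{[(15Z)-3-(naphthalen-2-ylmethoxy)tetracosa-2,15-dien-2-yl]oxy}silane (C2=C3 isomer mixture) | CCCCCCCC/C=C\CCCCCCCCCCCC(OCc1ccc2ccccc2c1)=C(C)O[Si](C)(C)C | intermediate
8 | (R)-2,2-dimethyl-1,3-dioxolane-4-carbaldehyde | CC1(C)OC[C@H](C=O)O1 | starting material
9 | (R)-3,3-dimethoxypropane-1,2-diol | COC(OC)[C@H](O)CO | intermediate
10 | (R)-3-[(tert-butyldiphenylsilyl)oxy]-1,1-dimethoxypropan-2-ol | COC(OC)[C@H](O)CO[Si](c1ccccc1)(c1ccccc1)C(C)(C)C | intermediate
11 | tert-butyl{[(R)-3,3-dimethoxy-2-(naphthalen-2-ylmethoxy)propyl]oxy}diphenylsilane | COC(OC)[C@H](OCc1ccc2ccccc2c1)CO[Si](c1ccccc1)(c1ccccc1)C(C)(C)C | intermediate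
12 | (R)-3,3-dimethoxy-2-(naphthalen-2-ylmethoxy)propan-1-ol | COC(OC)[C@H](OCc1ccc2ccccc2c1)CO | intermediate
13 | (R)-3,3-dimethoxy-2-(naphthalen-2-ylmethoxy)propanal | COC(OC)[C@H](OCc1ccc2ccccc2c1)C=O | intermediate
14 | (3R,4R,5R)-3-[(Z)-henicos-12-en-1-yl]-4-hydroxy-6,6-dimethoxy-3,5-bis(naphthalen-2-ylmethoxy)hexan-2-one (titanium-bound in the flask) | CCCCCCCC/C=C\CCCCCCCCCCC[C@]([C@H](O)[C@@H](OCc1ccc2ccccc2c1)C(OC)OC)(OCc1ccc2ccccc2c1)C(C)=O | intermediate
15 | (2R,3R,4R)-2-[(Z)-henicos-12-en-1-yl]-3-hydroxy-5-methoxy-2,4-bis(naphthalen-2-ylmethoxy)cyclohexan-1-one (both C5 epimers) | CCCCCCCC/C=C\CCCCCCCCCCC[C@]1(OCc2ccc3ccccc3c2)C(=O)CC(OC)[C@H](OCc2ccc3ccccc3c2)[C@H]1O | intermediate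
16 | (4S,5R,6R)-6-[(Z)-henicos-12-en-1-yl]-5-hydroxy-4,6-bis(naphthalen-2-ylmethoxy)cyclohex-2-en-1-one | CCCCCCCC/C=C\CCCCCCCCCCC[C@]1(OCc2ccc3ccccc3c2)C(=O)C=C[C@H](OCc2ccc3ccccc3c2)[C@H]1O | intermediate
17 | (4S,5R,6R)-6-[(Z)-henicos-12-en-1-yl]-4,5,6-trihydroxycyclohex-2-en-1-one | CCCCCCCC/C=C\CCCCCCCCCCC[C@]1(O)C(=O)C=C[C@H](O)[C@H]1O | target

**Count and risks**

Total step count: 10. Longest linear sequence: 7 steps (8 → 9 → 10 → 11 → 12 → 13 → 16 → 17).

Steps most likely to fail, riskiest first:

Risk 1, step 9: the acetal may ionise before the aldehyde has reacted, so that the enol silane attacks C3 instead of C5; the C3 oxocarbenium ion may lose a proton (which would scramble C4) or the aldolate may undergo retro-aldol cleavage during the second stage; and simple diastereoselection at C6 may be insufficient. The fallback for step 9 sets out from 7 and 13, comes back to the route at 16 and makes the two bonds in separate flasks. A MgBr2·OEt2-mediated, chelation-controlled Mukaiyama aldol addition (CH2Cl2, –78 → –20 °C), which does not activate the acetal, should give aldol adduct 14, now isolated so that diastereomers can be separated. Me3SiOTf and i-Pr2NEt (CH2Cl2, –78 → 0 °C) should then silylate O5, convert the methyl ketone into its enol silane and ionise the acetal, so that an intramolecular Mukaiyama addition closes the ring to the trimethylsilyl-protected methoxy ketone F1, which is the O5-trimethylsilyl ether of 15. DBU should eliminate methanol from F1 to give the trimethylsilyl-protected enone F2, which is the O5-trimethylsilyl ether of 16, and AcOH–THF–H2O should remove the silyl group from F2 to give 16.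

Risk 2, step 3: silylation may compete toward the methyl group and give the terminal enol silane, which would later react through C2 first. The fallback for step 3 sets out from 6 and comes back to the route at 7. Isopropenyl acetate with p-toluenesulfonic acid monohydrate (cat.) at reflux should give the enol acetates under equilibrating conditions. The tetrasubstituted enol acetate (15Z)-3-(naphthalen-2-ylmethoxy)tetracosa-2,15-dien-2-yl acetate F3 is stable to chromatography and is separated from the terminal isomer. MeLi (2 equiv, THF, –78 → 0 °C) followed by Me3SiCl should then convert F3 into 7 free of its regioisomer.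

Risk 3, step 10: a naphthylmethyl oxocarbenium ion may cyclise onto the free C5 hydroxyl to give a naphthylidene acetal, cleavage at the tertiary ether may be slow, and the liberated allylic alcohol may be over-oxidised. The fallback for step 10 sets out from 16 and comes back to the route at 17. O5 is first silylated (Et3SiOTf, 2,6-lutidine, CH2Cl2, –78 °C) to the triethylsilyl-protected enone F4, which is the O5-triethylsilyl ether of 16. DDQ under the buffered conditions should then convert F4 into the triethylsilyl-protected diol F5, which is the O5-triethylsilyl ether of 17, and HF·pyridine in THF–pyridine at 0 °C should release 17 from F5.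

Further compounds
F1 | step 9 | trimethylsilyl-protected methoxy ketone, the O5-trimethylsilyl ether of 15 (ring configurations as in 15, both epimers at the methoxy carbon) | CCCCCCCC/C=C\CCCCCCCCCCC[C@]1(OCc2ccc3ccccc3c2)C(=O)CC(OC)[C@H](OCc2ccc3ccccc3c2)[C@H]1O[Si](C)(C)C
F2 | step 9 | trimethylsilyl-protected enone, (4S,5R,6R)-6-[(Z)-henicos-12-en-1-yl]-4,6-bis(naphthalen-2-ylmethoxy)-5-[(trimethylsilyl)oxy]cyclohex-2-en-1-one | CCCCCCCC/C=C\CCCCCCCCCCC[C@]1(OCc2ccc3ccccc3c2)C(=O)C=C[C@H](OCc2ccc3ccccc3c2)[C@H]1O[Si](C)(C)C
F3 | step 3 | (15Z)-3-(naphthalen-2-ylmethoxy)tetracosa-2,15-dien-2-yl acetate | CCCCCCCC/C=C\CCCCCCCCCCCC(OCc1ccc2ccccc2c1)=C(C)OC(C)=O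
F4 | step 10 | triethylsilyl-protected enone, (4S,5R,6R)-6-[(Z)-henicos-12-en-1-yl]-4,6-bis(naphthalen-2-ylmethoxy)-5-[(triethylsilyl)oxy]cyclohex-2-en-1-one | CCCCCCCC/C=C\CCCCCCCCCCC[C@]1(OCc2ccc3ccccc3c2)C(=O)C=C[C@H](OCc2ccc3ccccc3c2)[C@H]1O[Si](CC)(CC)CC
F5 | step 10 | triethylsilyl-protected diol, (4S,5R,6R)-6-[(Z)-henicos-12-en-1-yl]-4,6-dihydroxy-5-[(triethylsilyl)oxy]cyclohex-2-en-1-one | CCCCCCCC/C=C\CCCCCCCCCCC[C@]1(O)C(=O)C=C[C@H](O)[C@H]1O[Si](CC)(CC)CC
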